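If a run with its gas held makes more product than its solution holds of gas at saturation, keep its books by the feed.

| setting | Thursday's | flask |
|---|---|---|
| left-handed substrate | 0.054 M | 0.036 M |
| right-handed substrate | 0.054 M | 0.036 M |
| gas | 2.9 mM (held) | 2.9 mM (held) |
| remark | run made earlier |  |
| time |  | 10 min |

- Thursday's (time / min: left-handed substrate / %, left-handed product / %): 0.500: 25.6, 29.5; 1.00: 11.0, 52.6; 1.50: 3.3, 66.4; 2.00: 0, 70.5; 2.50: 0.7, 72.7; 3.00: 0.2, 73.2

(scatter of a reading: 1 percentage point)

- partner is single-handed; left-handed substrate and right-handed substrate are mirror images of each other, charged as a racemate, each of them at the stated concentration
- at the start none of the gas is in solution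
- the reaction counts as stopped when no species that holds the left-handed substrate and right-handed substrate together changes by six tenths of a point or more over the second half of the time
- the handed part of partner does not stay in what it makes, so the products of the two hands are mirror images too

- the state of affairs at 10 min: stopped, and by what, or still going (forward and back rates have come level / all of the left-handed substrate has reacted / it is still moving)
- part of the left-handed substrate and right-handed substrate together gone at 10 min
- the left-handed product standing at 10 min, as a percentage of the left-handed substrate and right-handed substrate together charged

Open the ledger on Thursday's run, where gas is held, so the substrates are the limiting reagent. First entry: left-handed substrate is half of Thursday's charge, yet left-handed product reads 73.2% at 3.00 min, more than that, so right-handed substrate must pay in as well. Second entry: 26.8% stands outside the readings. Third entry: the left-handed product of that last reading amounts to 0.0791 M, far more than the 2.9 mM of gas that saturates the solution, so reckon with a feed, and take as its estimate the mean rate of left-handed product up to the first reading, which carries that reading's scatter: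

feed = 0.0637 M min⁻¹

Now define the closing time, the product to be made divided by the feed. Read Thursday's plateau as the product share, and assume this flask has the same feed, since its gas is the same:

Thursday's: 1.24 min; 3.00 min is 2.42 closing times
this flask: 0.827 min; 10 min is 12.1 closing times

Thursday's left-handed substrate reads 0.2% at its last reading, and this flask runs far longer in closing times. So expect this flask stopped, its left-handed substrate as low as that reading. The product share here is borrowed from Thursday's, not reckoned.

The forecast says all of the left-handed substrate has reacted, conversion 100% (97% to 100%), left-handed product 73% (67% to 79%), on the ground that “Ten minutes is over three times the time needed”.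

The flask gives all of the left-handed substrate has reacted, conversion 100%, left-handed product 77.0%.

    partner + left-handed substrate → left-handed product (k = 36.5 L mol⁻¹ s⁻¹)
    partner + right-handed substrate → right-handed product (k = 0.201 L mol⁻¹ s⁻¹)
    left-handed substrate ⇌ achiral form (K = 0.0815, k = 6.05 s⁻¹)
    right-handed substrate ⇌ achiral form (K = 0.0815, k = 6.05 s⁻¹)
    achiral form → decomposed reagent (k = 0.170 s⁻¹)
    gas ⇌ partner, rate k6*(csat - [partner]) (kL = 0.516 s⁻¹)
    partner → decomposition product (k = 2.48 × 10⁻⁴ s⁻¹)

Redo the reckoning with this flask's own product share: its closing time becomes 0.870 min, so 10 min is 11.5 closing times. Then take the neighbouring flask, the same charge read at 4.0 min. That is 4.60 closing times, more than the 2.42 of Thursday's last reading. The books of the neighbouring flask are closed: left-handed substrate 0%, right-handed substrate 0%, achiral form 0%, left-handed product 77.0%, right-handed product 0.428%, decomposed reagent 22.6%.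

(The data are calculated for an exercise.)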